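**Retrosynthetic overview**
1. Target 21 ⇐ exocyclic alkene 20 by Markovnikov HAT hydrobromination (tertiary C–Br last); 20 ⇐ alcohol 18 by SN2 (OH → Br, inversion); vinyl chloride ⇐ aldehyde 17 (Takai).
2. trans-Chlorohydrin 15 ⇐ chloride opening of epoxide 14; epoxide face ⇐ OH-directed epoxidation of cyclohexenol 11; exocyclic CH2 ⇐ ketone 13.
3. The only ring (cyclohexene 11) ⇐ ring-closing metathesis of acyclic diene 10.
4. Key C–C bond: chelation-controlled intermolecular carbonyl allylation of aldehyde 8 with methallylstannane 9.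
5. Aldehyde 8 ⇐ Evans alkylation of the pent-4-enoyl oxazolidinone with BnOCH2Cl (first stereocentre).

Assumption: the SMILES is read as (1R,2S,4S,5R)-1,4-dibromo-5-chloro-2-[(E)-2-chloroethenyl]-1,5-dimethylcyclohexane, i.e. the C–Cl bond, the secondary C–Br bond and the chlorovinyl group are all cis and the tertiary C–Br bond is trans to them.

**Route**

Step 1
Reactants: 1 (R)-4-benzyloxazolidin-2-one; 2 pent-4-enoyl chloride
Product: 3 (R)-4-benzyl-3-(pent-4-enoyl)oxazolidin-2-one
Conditions: Et3N, DMAP (cat.), CH2Cl2, 0 °C → rt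
Reagents that add atoms: none
Why: DMAP-catalysed N-acylation of the oxazolidinone by the acid chloride installs the Evans auxiliary and creates no stereocentre.

Step 2
Reactants: 3 (R)-4-benzyl-3-(pent-4-enoyl)oxazolidin-2-one; 4 benzyl chloromethyl ether
Product: 6 (R)-4-benzyl-3-[(S)-2-[(benzyloxy)methyl]pent-4-enoyl]oxazolidin-2-one, via chlorotitanium Z-enolate 5 (not isolated)
Conditions: TiCl4, i-Pr2NEt, CH2Cl2, 0 °C; then 4, 0 °C
Reagents that add atoms: titanium tetrachloride, Cl[Ti](Cl)(Cl)Cl (Ti and Cl stay in 5 only)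
Why: Evans alkylation, in which the chelated Z-enolate 5 is attacked by the BnOCH2+ electrophile on the face opposite the 4-benzyl group, sets the α-stereocentre (S), the future ring CH that carries the chlorovinyl group.

Step 3
Reactants: 6 (R)-4-benzyl-3-[(S)-2-[(benzyloxy)methyl]pent-4-enoyl]oxazolidin-2-one
Product: 7 (R)-2-[(benzyloxy)methyl]pent-4-en-1-ol
Conditions: LiBH4, H2O (1 equiv), Et2O, 0 °C
Reagents that add atoms: none
Why: Reductive cleavage of the N-acyl oxazolidinone by LiBH4 gives the primary alcohol and returns the auxiliary without touching the stereocentre (the descriptor changes only through CIP priorities).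

Step 4
Reactants: 7 (R)-2-[(benzyloxy)methyl]pent-4-en-1-ol
Product: 8 (S)-2-[(benzyloxy)methyl]pent-4-enal
Conditions: Dess–Martin periodinane, NaHCO3, CH2Cl2, 0 °C → rt; used at once
Reagents that add atoms: none
Why: Buffered Dess–Martin oxidation gives the α-branched aldehyde under non-basic conditions, so it does not epimerise.

Step 5
Reactants: 8 (S)-2-[(benzyloxy)methyl]pent-4-enal; 9 tributyl(2-methylallyl)stannane
Product: 10 (4R,5S)-5-[(benzyloxy)methyl]-2-methylocta-1,7-dien-4-ol
Conditions: MgBr2·OEt2, CH2Cl2, −78 °C; then 9, −78 → −20 °C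
Reagents that add atoms: none
Why: Keck-type chelation-controlled carbonyl allylation, in which MgBr2 bridges the aldehyde and β-benzyloxy oxygens and the methallylstannane adds to the chelate face anti to the α-allyl group, joins the two fragments and sets the carbinol centre as 4R (anti product).

Step 6
Reactants: 10 (4R,5S)-5-[(benzyloxy)methyl]-2-methylocta-1,7-dien-4-ol
Product: 11 (1R,6S)-6-[(benzyloxy)methyl]-3-methylcyclohex-3-en-1-ol
Conditions: Grubbs II (5 mol %), CH2Cl2 (5 mM), 40 °C
Reagents that add atoms: none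
Why: Ring-closing metathesis of the 1,1-disubstituted and the monosubstituted alkene closes the only ring as a trisubstituted cyclohexene with loss of ethene and changes no stereocentre.

Step 7
Reactants: 11 (1R,6S)-6-[(benzyloxy)methyl]-3-methylcyclohex-3-en-1-ol
Product: 12 (1S,3R,4S,6R)-4-[(benzyloxy)methyl]-1-methyl-7-oxabicyclo[4.1.0]heptan-3-ol
Conditions: VO(acac)2 (5 mol %), t-BuOOH, CH2Cl2, 0 °C → rt
Reagents that add atoms: tert-butyl hydroperoxide, CC(C)(C)OO
Why: Hydroxyl-directed vanadium-catalysed epoxidation of the cyclic homoallylic alcohol delivers oxygen to the alkene face syn to the OH group, which sets both epoxide carbons.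

Step 8
Reactants: 12 (1S,3R,4S,6R)-4-[(benzyloxy)methyl]-1-methyl-7-oxabicyclo[4.1.0]heptan-3-ol
Product: 13 (1S,4S,6R)-4-[(benzyloxy)methyl]-1-methyl-7-oxabicyclo[4.1.0]heptan-3-one
Conditions: Dess–Martin periodinane, NaHCO3, CH2Cl2, 0 °C → rt
Reagents that add atoms: none
Why: Dess–Martin oxidation of the secondary alcohol gives the ketone under neutral conditions that spare the β,γ-epoxide and the α-stereocentre.

Step 9
Reactants: 13 (1S,4S,6R)-4-[(benzyloxy)methyl]-1-methyl-7-oxabicyclo[4.1.0]heptan-3-one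
Product: 14 (1S,4R,6R)-4-[(benzyloxy)methyl]-1-methyl-3-methylidene-7-oxabicyclo[4.1.0]heptane
Conditions: Cp2TiMe2, toluene–THF, 65 °C, dark
Reagents that add atoms: dimethyltitanocene (Petasis reagent), [CH3-].[CH3-].[Ti+4].c1cc[cH-]c1.c1cc[cH-]c1
Why: Petasis methylenation with the non-basic titanium methylidene turns the ketone into the exocyclic alkene without enolisation, epimerisation or β-elimination of the epoxide.

Step 10
Reactants: 14 (1S,4R,6R)-4-[(benzyloxy)methyl]-1-methyl-3-methylidene-7-oxabicyclo[4.1.0]heptane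
Product: 15 (1R,2R,5R)-5-[(benzyloxy)methyl]-2-chloro-2-methyl-4-methylidenecyclohexan-1-ol
Conditions: TiCl4 (1.1 equiv), CH2Cl2, −78 °C; aq NaHCO3
Reagents that add atoms: titanium tetrachloride, Cl[Ti](Cl)(Cl)Cl
Why: Lewis-acid epoxide opening, in which chloride attacks the tertiary carbon anti to oxygen (Markovnikov and trans-diaxial, Fürst–Plattner), forms the tertiary chloride with inversion and leaves the secondary alcohol trans to it.

Step 11
Reactants: 15 (1R,2R,5R)-5-[(benzyloxy)methyl]-2-chloro-2-methyl-4-methylidenecyclohexan-1-ol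
Product: 16 (1R,2R,5R)-2-chloro-5-(hydroxymethyl)-2-methyl-4-methylidenecyclohexan-1-ol
Conditions: BCl3 (1 M in CH2Cl2), pentamethylbenzene, CH2Cl2, −78 °C; aq NaHCO3
Reagents that add atoms: none
Why: BCl3 cleaves the benzyl ether at −78 °C while pentamethylbenzene traps the benzyl cation (Friedel–Crafts), so the alkene and the tertiary chloride are left alone.

Step 12
Reactants: 16 (1R,2R,5R)-2-chloro-5-(hydroxymethyl)-2-methyl-4-methylidenecyclohexan-1-ol
Product: 17 (1R,4R,5R)-4-chloro-5-hydroxy-4-methyl-2-methylidenecyclohexane-1-carbaldehyde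
Conditions: TEMPO (10 mol %), PhI(OAc)2, CH2Cl2, rt; used crude
Reagents that add atoms: none
Why: TEMPO/PhI(OAc)2 oxidation is selective for the primary alcohol over the hindered axial secondary one and gives the aldehyde without base.

Step 13
Reactants: 17 (1R,4R,5R)-4-chloro-5-hydroxy-4-methyl-2-methylidenecyclohexane-1-carbaldehyde
Product: 18 (1R,2R,5S)-2-chloro-5-[(E)-2-chloroethenyl]-2-methyl-4-methylidenecyclohexan-1-ol
Conditions: CrCl2 (6 equiv), CHCl3 (2 equiv), THF, 65 °C
Reagents that add atoms: chloroform, ClC(Cl)Cl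
Why: Takai chloro-olefination with the gem-dichromium species from CHCl3/CrCl2 converts the aldehyde into the (E)-vinyl chloride and is placed before any C–Br bond exists, so Cr(II) meets no reducible bromide.

Step 14
Reactants: 18 (1R,2R,5S)-2-chloro-5-[(E)-2-chloroethenyl]-2-methyl-4-methylidenecyclohexan-1-ol
Product: 20 (1R,2S,4S)-2-bromo-1-chloro-4-[(E)-2-chloroethenyl]-1-methyl-5-methylidenecyclohexane, via secondary triflate 19 (not isolated)
Conditions: Tf2O, pyridine, CH2Cl2, −78 → −30 °C; then n-Bu4NBr, toluene, −30 °C → rt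
Reagents that add atoms: trifluoromethanesulfonic anhydride, O=S(=O)(OS(=O)(=O)C(F)(F)F)C(F)(F)F (in 19 only); tetrabutylammonium bromide, CCCC[N+](CCCC)(CCCC)CCCC.[Br-]
Why: Triflation followed by SN2 displacement with bromide inverts the carbinol carbon, so the secondary bromide ends equatorial and cis to the tertiary chloride.

Step 15
Reactants: 20 (1R,2S,4S)-2-bromo-1-chloro-4-[(E)-2-chloroethenyl]-1-methyl-5-methylidenecyclohexane
Product: 21 (1R,2S,4S,5R)-1,4-dibromo-5-chloro-2-[(E)-2-chloroethenyl]-1,5-dimethylcyclohexane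
Conditions: Co(acac)2 (25 mol %), t-BuOOH (25 mol %), Et3SiH, TsBr, n-PrOH, rt
Reagents that add atoms: 4-methylbenzenesulfonyl bromide, Cc1ccc(cc1)S(Br)(=O)=O
Why: Mukaiyama-type cobalt-hydride HAT hydrobromination adds H• to the CH2 end of the 1,1-disubstituted alkene (the vinyl chloride is inert) and the tertiary radical takes Br from TsBr on the equatorial face, because the axial face is blocked by the syn-axial C–Cl bond, which sets the last stereocentre (R).

**Compound list**
1 | (R)-4-benzyloxazolidin-2-one | O=C1N[C@H](Cc2ccccc2)CO1 | starting material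
2 | pent-4-enoyl chloride | C=CCCC(Cl)=O | starting material
3 | (R)-4-benzyl-3-(pent-4-enoyl)oxazolidin-2-one | C=CCCC(=O)N1[C@H](Cc2ccccc2)COC1=O | intermediate
4 | benzyl chloromethyl ether | ClCOCc1ccccc1 | starting material
5 | chlorotitanium Z-enolate of 3 | C=CC/C=C(\O[Ti](Cl)(Cl)Cl)N1[C@H](Cc2ccccc2)COC1=O | intermediate
6 | (R)-4-benzyl-3-[(S)-2-[(benzyloxy)methyl]pent-4-enoyl]oxazolidin-2-one | O=C([C@H](COCc1ccccc1)CC=C)N1[C@H](Cc2ccccc2)COC1=O | intermediate
7 | (R)-2-[(benzyloxy)methyl]pent-4-en-1-ol | OC[C@H](COCc1ccccc1)CC=C | intermediate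
8 | (S)-2-[(benzyloxy)methyl]pent-4-enal | O=C[C@H](COCc1ccccc1)CC=C | intermediate
9 | tributyl(2-methylallyl)stannane | CCCC[Sn](CCCC)(CCCC)CC(C)=C | starting material
10 | (4R,5S)-5-[(benzyloxy)methyl]-2-methylocta-1,7-dien-4-ol | C=C(C)C[C@@H](O)[C@H](COCc1ccccc1)CC=C | intermediate
11 | (1R,6S)-6-[(benzyloxy)methyl]-3-methylcyclohex-3-en-1-ol | C1=C(C)C[C@@H](O)[C@H](COCc2ccccc2)C1 | intermediate
12 | (1S,3R,4S,6R)-4-[(benzyloxy)methyl]-1-methyl-7-oxabicyclo[4.1.0]heptan-3-ol | C[C@]12C[C@@H](O)[C@H](COCc3ccccc3)C[C@H]1O2 | intermediate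
13 | (1S,4S,6R)-4-[(benzyloxy)methyl]-1-methyl-7-oxabicyclo[4.1.0]heptan-3-one | C[C@]12CC(=O)[C@H](COCc3ccccc3)C[C@H]1O2 | intermediate
14 | (1S,4R,6R)-4-[(benzyloxy)methyl]-1-methyl-3-methylidene-7-oxabicyclo[4.1.0]heptane | C[C@]12CC(=C)[C@H](COCc3ccccc3)C[C@H]1O2 | intermediate
15 | (1R,2R,5R)-5-[(benzyloxy)methyl]-2-chloro-2-methyl-4-methylidenecyclohexan-1-ol | C[C@@]1(Cl)CC(=C)[C@H](COCc2ccccc2)C[C@H]1O | intermediate
16 | (1R,2R,5R)-2-chloro-5-(hydroxymethyl)-2-methyl-4-methylidenecyclohexan-1-ol | C[C@@]1(Cl)CC(=C)[C@H](CO)C[C@H]1O | intermediate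
17 | (1R,4R,5R)-4-chloro-5-hydroxy-4-methyl-2-methylidenecyclohexane-1-carbaldehyde | C[C@@]1(Cl)CC(=C)[C@H](C=O)C[C@H]1O | intermediate
18 | (1R,2R,5S)-2-chloro-5-[(E)-2-chloroethenyl]-2-methyl-4-methylidenecyclohexan-1-ol | C[C@@]1(Cl)CC(=C)[C@H](/C=C/Cl)C[C@H]1O | intermediate
19 | (1R,2R,5S)-2-chloro-5-[(E)-2-chloroethenyl]-2-methyl-4-methylidenecyclohexyl trifluoromethanesulfonate | C[C@@]1(Cl)CC(=C)[C@H](/C=C/Cl)C[C@H]1OS(=O)(=O)C(F)(F)F | intermediate
20 | (1R,2S,4S)-2-bromo-1-chloro-4-[(E)-2-chloroethenyl]-1-methyl-5-methylidenecyclohexane | C[C@@]1(Cl)CC(=C)[C@H](/C=C/Cl)C[C@@H]1Br | intermediate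
21 | (1R,2S,4S,5R)-1,4-dibromo-5-chloro-2-[(E)-2-chloroethenyl]-1,5-dimethylcyclohexane | C[C@@]1(Cl)C[C@@](C)(Br)[C@H](/C=C/Cl)C[C@@H]1Br | target

**Totals and risks**
Total step count: 15. Longest linear sequence: 15 steps (1 and 2 → 21); 4 and 9 enter as side inputs.

Most likely to fail, first: step 14. In the ground-state chair the triflate is axial and its backside is covered by the anti-periplanar axial C–Cl bond. Substitution must therefore pass through the ring-flipped chair, where the chlorovinyl group is axial and syn to the incoming bromide; elimination or chloronium participation (retention, Cl/Br scrambling) may win. The fallback sets out from 18 and comes back at 20, and it avoids backside attack altogether. Oxidise 18 with Dess–Martin periodinane to the α-chloro ketone (2R,5S)-2-chloro-5-[(E)-2-chloroethenyl]-2-methyl-4-methylidenecyclohexan-1-one F1. Reduce with NaBH4 in MeOH at −40 °C, hydride entering axially and anti to the axial C–Cl bond, to the equatorial cis-chlorohydrin (1S,2R,5S)-2-chloro-5-[(E)-2-chloroethenyl]-2-methyl-4-methylidenecyclohexan-1-ol F2. Sulfonylate with quinoline-8-sulfonyl chloride (pyridine, DMAP) to the quinoline-8-sulfonate F3. Treat with TiBr4 in CH2Cl2 at −78 °C: titanium chelated by the leaving group hands bromide to the same face (SNi, retention) and gives 20.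

Second: step 15. The face on which the tertiary radical takes bromine is predicted, not proven, and the epimeric bromide or reduced material may form. The fallback sets out from 20 and comes back at 21 by a polar instead of a radical bromide transfer. Mukaiyama hydration (Mn(dpm)3, PhSiH3, O2, i-PrOH) gives the tertiary alcohol (1R,2S,4S,5R)-4-bromo-5-chloro-2-[(E)-2-chloroethenyl]-1,5-dimethylcyclohexan-1-ol F4 (either epimer at the carbinol carbon serves). Me3SiBr in CH2Cl2 at −40 °C then ionises it, and the tertiary ion pair collapses anti to the axial C–Cl bond to 21.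

Third: step 9. The β,γ-epoxy ketone may not survive 65 °C with the titanium reagent (epoxide opening, epimerisation next to the ketone). The fallback sets out from 13 and comes back at 14 by addition–elimination instead of a metal methylidene. Me3SiCH2Li/CeCl3 (non-basic organocerium, THF, −78 °C) adds to the ketone to give the β-hydroxysilane (1S,4S,6R)-4-[(benzyloxy)methyl]-1-methyl-3-[(trimethylsilyl)methyl]-7-oxabicyclo[4.1.0]heptan-3-ol F5 (mixture at the new carbinol carbon). KH in THF at 0 °C then effects Peterson syn-elimination to 14.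

**Further compounds**
F1 | step 14 | (2R,5S)-2-chloro-5-[(E)-2-chloroethenyl]-2-methyl-4-methylidenecyclohexan-1-one | C[C@@]1(Cl)CC(=C)[C@H](/C=C/Cl)CC1=O
F2 | step 14 | (1S,2R,5S)-2-chloro-5-[(E)-2-chloroethenyl]-2-methyl-4-methylidenecyclohexan-1-ol | C[C@@]1(Cl)CC(=C)[C@H](/C=C/Cl)C[C@@H]1O
F3 | step 14 | (1S,2R,5S)-2-chloro-5-[(E)-2-chloroethenyl]-2-methyl-4-methylidenecyclohexyl quinoline-8-sulfonate | C[C@@]1(Cl)CC(=C)[C@H](/C=C/Cl)C[C@@H]1OS(=O)(=O)c1cccc2cccnc12
F4 | step 15 | (1R,2S,4S,5R)-4-bromo-5-chloro-2-[(E)-2-chloroethenyl]-1,5-dimethylcyclohexan-1-ol | C[C@@]1(Cl)C[C@@](C)(O)[C@H](/C=C/Cl)C[C@@H]1Br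
F5 | step 9 | (1S,4S,6R)-4-[(benzyloxy)methyl]-1-methyl-3-[(trimethylsilyl)methyl]-7-oxabicyclo[4.1.0]heptan-3-ol | C[C@]12CC(O)(C[Si](C)(C)C)[C@H](COCc3ccccc3)C[C@H]1O2
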